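If the monomer in chains stays at zero for hours and then climbs steadily, I read two things off the run that shows the climb.

in all of them: solid monomer 2.8 M
- alder: initiator 14 mM; the very flask that is asked about, followed so far
- birch: initiator 21 mM; run made earlier
- flask: initiator 14 mM; time 15 h

- alder (time / h: monomer in chains / %): 0.250: 0; 0.833: 0; 1.33: 0; 2.00: 0; 3.00: 0
- birch (time / h: monomer in chains / %): 3.00: 0; 6.00: 3; 10.0: 16; 12.0: 20; 15.0: 35

(each reading ± 2 percentage points)

- solid monomer is a solid; its amount is given per volume of the solution
- the analysis behind the earlier runs scatters by 2 percentage points, standard deviation
- at the start none of the solid monomer is in solution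

- green: doubling the solubility of the solid monomer, all else as stated
- red: doubling the amount of initiator, all else as stated
- grey: doubling the dissolution coefficient of the solid monomer, all else as stated

* monomer in chains at 15 h, in percent of the solid monomer charged
* the change that raises the amount of monomer in chains at 15 h, in percent of the solid monomer charged most ("none" if none brings more than 2 percentage points) (green / red / grey / none)
* amount of monomer in chains at 15 h, in percent of the solid monomer charged, after green

Birch climbs at 0.0356 h⁻¹, as a fraction of the charge, between 6.00 h and 15.0 h. Traced back, that line meets zero at 5.16 h, its onset (induction period), and both are readings with their scatter. The onset dose, initiator charged times hours to onset, is 108 mM·h, and I assume it stays the same at this charge of solid monomer, with the climb unchanged.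

For alder this puts the onset at 7.73 h, later than its last flat reading at 3.00 h, and the climb then gives 25.8% at 15 h. By the same reckoning red puts the onset at 3.87 h, an estimated gain of 14 percentage points. Grey, if dissolving feeds the climb, doubles it and gains 26 points, reaching 51.6%. Green doubles it on the same condition and also raises the level free monomer can reach, so I choose green and put it at that figure too.

The forecast gives 23%, green as best and 45% after green, both numbers lower than mine, in the words “Green is the most robust choice, though red runs it close.” The simulation of alder gives 26.5%, and green as best, reaching 63.3%: green gains 37 points, grey 25 points and red 13 points.

    monomer in chains + living end → free monomer + living end, rate k1*[living end] as long as [monomer in chains] is above zero (k = 0.160 min⁻¹)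
    solid monomer ⇌ free monomer, rate k2*(cs2 - [free monomer]) while solid is left; crystals form when [free monomer] > cs2 (solubility = 2.20 M, k = 0.00170 min⁻¹)
    free monomer + initiator → living end + monomer in chains (k = 0.00160 L mol⁻¹ min⁻¹)
    initiator ⇌ dormant form (K = 0.520, k = 8.00 × 10⁻⁴ min⁻¹)
    free monomer + living end → monomer in chains + living end, rate k5*[living end]*[free monomer] (k = 0.310 L mol⁻¹ min⁻¹)

The onset dose gave 25.8% for alder against the simulated 26.5%. For a neighbour of alder charged with 0.024 M of initiator it gives an onset of 4.50 h and 37.4% at 15 h, and that neighbour stands at 36.6%. In alder, free monomer is made 2.89 times as fast as it is used up, each step taken net, at 5.74 h, and that ratio is 0.952 at 15.0 h. At that hour alder holds 43.4% of the charge as free monomer, 26.5% in chains and 30.1% as solid monomer.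

(All runs come from a simulation with constants of no real substance; noise was put on by code.)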